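The slowness with which D gives back what it has taken is the quantity to reckon in these flasks.

    X + L ⇌ X.L (K1 = 48 M⁻¹, k1 = 676 M⁻¹ s⁻¹, Ea1 = 47.0 kJ mol⁻¹, ΔH1 = −1.00 kJ mol⁻¹)
    X + L ⇌ D (K2 = 280 M⁻¹, k2 = 23.0 M⁻¹ s⁻¹, Ea2 = 40.0 kJ mol⁻¹, ΔH2 = −51.0 kJ mol⁻¹)
    X.L + G ⇌ D + G, rate k3*[G]*[X.L] forward; the back reaction follows from the equilibrium constant (k3 = 941 M⁻¹ s⁻¹, Ea3 = 49.0 kJ mol⁻¹)
    X.L ⇌ Q (K4 = 0.39, k4 = 0.00441 s⁻¹, Ea4 = 104 kJ mol⁻¹, ΔH4 = 2.00 kJ mol⁻¹)
    Z ⇌ L, rate k5*(csat - [L]) (k5 = 10.3 s⁻¹, csat = 9.9 mM)
    (constants at 50 °C)

| setting | midnight | spring | noon | summer |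
|---|---|---|---|---|
| X | 0.30 M | 0.30 M | 0.30 M | 0.30 M |
| Z | 9.9 mM (held) | 9.9 mM (held) | 9.9 mM (held) | 9.9 mM (held) |
| G | 0.05 mol% | 0.05 mol% | 0.05 mol% | 0.05 mol% |
| temperature | 110 °C | 50 °C | 80 °C |  |
| time | 6.0 s | 6.0 s | 6.0 s | 6.0 s |
| remark |  |  |  | at 110 °C until 2.0 s, from then on at 50 °C |

- at the start none of L is dissolved
- constants are those at 50 °C; use the activation energies and enthalpies for any other temperature

1. the flask that comes out highest in share of X.L in all that became X.L or D or Q, or "all alike" when all lie within 1.5 percentage points (midnight / spring / noon / summer / all alike)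
2. share of X.L in all that became X.L or D or Q, midnight
3. share of X.L in all that became X.L or D or Q, spring
4. share of X.L in all that became X.L or D or Q, noon
5. share of X.L in all that became X.L or D or Q, summer

First, what share does a flask hold at rest? X.L and D each contain one X and one L, and Q forms from X.L in a first-order step, so the concentration of L cancels from the resting ratios. In the spring flask, D stands to X.L as the ratio of the two formation constants, 5.83, and Q to X.L as 0.39, so the resting share is 13.8 %. Step 1 speeds up 15-fold from spring to midnight; with its activation energy, this measures the span in inverse temperature. Scaling the constants across that span gives a midnight resting share of 57.0 %.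

Second, is rest reached in 6.0 s? G stands at 0.150 mM. Define the return rate b, the sum of D's back-rate constants through steps 2 and 3, 0.106 s⁻¹ in spring. Step 1 takes up L at a pseudo-first-order rate of about 203 s⁻¹, far faster than D returns, so it acts as a fast pre-equilibrium. With X.L replaced by its mean over the run, the ratio r of D to X.L climbs as its resting value times one minus exp(−bt). In midnight, 1/b is 0.0412 s, much shorter than the run, and the forward time of step 4 there, 0.529 s, is also shorter than the run, so midnight is expected under thermodynamic control at 57.0 %. In spring, 1/b is 9.43 s, longer than the run, so this flask is under kinetic control.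

Third, how far does spring get? Here r reaches 2.75, and with Q at 0.0265 of X.L the share is 26.5 %. Without a figure of its own, noon is expected between the two, and summer, which spends longer cold than hot, near spring. The choice of this reckoning is midnight.

The forecast also names midnight, with 57 % for midnight, 24.4 % for spring, 39.1 % for noon and 23.2 % for summer, holding for the hot flask that “everything equilibrates within 6 s”. Its spring share lies 2.1 percentage points below the reckoning here.

The simulation gives midnight, with 57.0 % for midnight, 24.7 % for spring, 39.8 % for noon and 23.6 % for summer. Midnight still reads 57.0 % at 60.0 s. In summer, b acts from the change onward, starting from the ratio 0.314 read at 2.00 s. It gives r = 2.23 at 6.00 s, less than the 2.65 read there.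

Read the summer flask at 25 s instead: the same b leaves 8.67 % of the distance to the resting ratio and gives r = 5.36. The simulated flask holds D at 59.9 % and X.L at 10.4 % of the X charged, a share of 13.3 %.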